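(The earlier runs and the new flask were computed for an exercise, and the scatter is random.)

1. A small charge of starting material, 0.23 M on Saturday, was consumed at a mean 1.50 mM/s over 90.0 s. Monday's charge, 4.09 times greater, was consumed at 1.68 mM/s over the same time. Both ran under the same gas phase.

| flask | starting material | gas phase | remark | time |
|---|---|---|---|---|
| Saturday's | 0.23 M | 53 mM (held) | run made earlier |  |
| Monday's | 0.94 M | 53 mM (held) | run made earlier |  |
| ash | 0.47 M | 53 mM (held) |  | 2.5 min |
| oak | 0.47 M | 53 mM (held) |  | 5.0 min |

- Saturday's (time / s: over-reaction product / %, starting material / %, target / %): 10.0: 0.4, 95.1, 5.7; 25.0: 2.6, 83.8, 13.8; 40.0: 4.4, 73.8, 20.8; 60.0: 11.3, 59.5, 27.2; 90.0: 22.7, 41.4, 36.3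
- Monday's (time / s: over-reaction product / %, starting material / %, target / %): 10.0: 0, 97.9, 1.4; 15.0: 0.3, 97.9, 2.7; 25.0: 1.0, 95.7, 4.7; 50.0: 2.2, 92.1, 6.7; 90.0: 6.0, 83.9, 10.0

(scatter of a reading: 0.5 percentage points)

- which of these there is most of at the end, counted by the starting material in it, ash (target / starting material / over-reaction product)
- which of these there is most of at the end, counted by the starting material in it, oak (target / starting material / over-reaction product)
- amount of the one of these that there is most of at the end, in percent of the starting material charged, ash
- amount of the one of these that there is most of at the end, in percent of the starting material charged, oak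

- at the start none of the gas phase is in solution

2. The factor on the rate, 1.12, is smaller than the factor on the charge, 4.09, so the reckoning here takes the passage of gas into solution as the rate-limiting step.

3. The charge of ash and oak lies between those two, so their rate is taken as the mean of the two rates: the gas feed 1.59 mM/s, the starting material consumed per second at the pace set by incoming gas.

4. Over 2.5 min, that feed amounts to 50.7% of the ash charge, so the reckoning expects 49.3% to stand as starting material.

5. Over 5.0 min, the same feed amounts to 101% of the oak charge. The rate slows, however, in Saturday's readings, which give 1.39 mM/s between 60.0 s and 90.0 s, a factor of 0.927 on its mean. So the reckoning expects a small remainder of starting material in oak, and it gives no figure for the split between the products.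

6. The forecast names starting material for ash at 50% (45% to 55%), a little above the reckoning here, and over-reaction product for oak at 70% (64% to 75%). Its ground: “This indicates gas-transfer limitation after a short lag”.

7. Ash holds most as starting material, 47.9%. Oak holds most as over-reaction product, 72.9%. Both lie inside the forecast's ranges.

    starting material + dissolved gas → target (k = 2.03 /M/s)
    target → over-reaction product (k = 0.0119 /s)
    gas phase ⇌ dissolved gas, rate k3*(csat - [dissolved gas]) (kL = 0.0327 /s)

8. Ash consumed 52.1% of its charge against the 50.7% reckoned from the gas feed. Oak consumed 95.7% against 101%, and its dissolved gas stood at 0.0191 M at the end, against 0.00349 M in ash. A neighbouring flask repeats ash with 1.9 M of starting material for the same 2.5 min. The gas feed gives it 12.6% of its charge consumed, and that neighbour in fact consumed 13.5%, with 86.5% left as starting material.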